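**Plan**

1. Retrosynthesis: the four aryl silyl ethers and the C3 hydroxyl come off first; ring C is then opened at C2–C3, which turns the flavanone into a diazomethyl aryl ketone whose O1 carries C2 as the CH2 of a benzyl ether.
2. Enabling feature: C2 is a methylene that is both α to the ether oxygen O1 and benzylic to the electron-rich resorcinol ring B. It sits six atoms from the carbene carbon C3, and the five-atom position is O1, which has no hydrogen, so a dirhodium carbene at C3 can only insert there and closes the six-membered ring C.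
3. Further cuts: O1–CH2 (Mitsunobu etherification with the ring B benzyl alcohol), C8–CH2 of the lavandulyl chain (Negishi coupling at an iodide placed ortho to the free phenol of ring A), and the bond between the lavandulyl stereocentre and its prenyl group (auxiliary alkylation).
4. Forward order: lavandulyl iodide (steps 1–4) and the ring B alcohol (steps 5–6) are joined to the ring A acetophenone (steps 7–10); diazo transfer, closure of ring C, C3 hydroxylation and desilylation follow (steps 11–14).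
5. Stereochemistry: the lavandulyl centre comes from the oxazolidinone auxiliary; C2 from the chiral dirhodium carboxylate, which chooses between the two diastereotopic C2–H bonds; C3 from C2, because the oxidant approaches the enolate anti to the ring B aryl group (2,3-trans).

Key step: step 12

Abbreviations: TBSO = tert-butyldimethylsilyloxy; TIPSO = triisopropylsilyloxy; lavandulyl = 5-methyl-2-(prop-1-en-2-yl)hex-4-en-1-yl. The lavandulyl descriptor changes from S (6, 7, 15) to R (from 16 on) only because the CIP rank of the CH2 group changes; the centre itself is never touched.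

Assumption: the sense in which a given enantiomer of Rh2(PTTL)4, dirhodium tetrakis(N-phthaloyl-tert-leucinate), differentiates the two C2–H bonds of 18 cannot be predicted with certainty; the route is written for the one with which a trial run shows the 2S epimer of 19 to predominate.

**Route**

Step 1
Reactants: 1 (S)-4-benzyl-1,3-oxazolidin-2-one; 2 3-methylbut-2-enoyl chloride
Product: 3 (S)-4-benzyl-3-(3-methylbut-2-enoyl)-1,3-oxazolidin-2-one
Conditions: n-BuLi, THF, −78 °C; then 2, −78 to 0 °C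
Reagents that add atoms: none
Why: N-acylation of the lithiated oxazolidinone by the acid chloride is a standard imide formation and attaches the auxiliary without affecting the trisubstituted alkene.

Step 2
Reactants: 3 (S)-4-benzyl-3-(3-methylbut-2-enoyl)-1,3-oxazolidin-2-one; 4 prenyl bromide (1-bromo-3-methylbut-2-ene)
Product: 5 (S)-4-benzyl-3-[(2S)-5-methyl-2-(prop-1-en-2-yl)hex-4-enoyl]-1,3-oxazolidin-2-one
Conditions: NaN(SiMe3)2, THF, −78 °C; then 4, −78 to −40 °C; cold quench
Reagents that add atoms: none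
Why: This is an Evans alkylation run in the deconjugative sense, in which γ-deprotonation gives the chelated Z-dienolate that reacts at its α-carbon with prenyl bromide on the face away from the benzyl group of the auxiliary, so the S centre is set and the double bond moves into the isopropenyl position.

Step 3
Reactants: 5 (S)-4-benzyl-3-[(2S)-5-methyl-2-(prop-1-en-2-yl)hex-4-enoyl]-1,3-oxazolidin-2-one
Product: 6 (S)-lavandulol
Conditions: LiBH4, H2O (1 equiv), Et2O, 0 °C
Reagents that add atoms: none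
Why: Reductive removal of the auxiliary by hydride attack on the imide carbonyl should give the primary alcohol and return the oxazolidinone without enolising the α-centre.

Step 4
Reactants: 6 (S)-lavandulol
Product: 7 (S)-lavandulyl iodide
Conditions: PPh3, imidazole, I2, CH2Cl2, 0 °C to rt
Reagents that add atoms: iodine, [I][I]
Why: The Appel reaction replaces the primary hydroxyl by iodide through the alkoxyphosphonium salt and involves neither the stereocentre nor the alkenes.

Step 5
Reactants: 8 2,4-dihydroxybenzaldehyde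
Product: 9 2,4-bis(TBSO)benzaldehyde
Conditions: TBSCl (2.3 equiv), imidazole, DMF, rt
Reagents that add atoms: tert-butyldimethylsilyl chloride, CC(C)(C)[Si](C)(C)Cl
Why: Silyl ether formation masks both phenols as groups that are inert to organozinc reagents, enolates and carbenes and that come off with fluoride at the end.

Step 6
Reactants: 9 2,4-bis(TBSO)benzaldehyde
Product: 10 [2,4-bis(TBSO)phenyl]methanol
Conditions: iBu2AlH, CH2Cl2, −78 °C; Rochelle salt work-up
Reagents that add atoms: none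
Why: Hydride reduction of the aldehyde at low temperature passes through a non-basic aluminium alkoxide, which should prevent migration of the ortho silyl group to the new benzylic oxygen.

Step 7
Reactants: 11 1-(2,4,6-trihydroxyphenyl)ethan-1-one
Product: 12 1-[2-hydroxy-4,6-bis(TIPSO)phenyl]ethan-1-one
Conditions: TIPSCl (2.1 equiv), imidazole, DMF, 0 °C to rt
Reagents that add atoms: triisopropylsilyl chloride, CC(C)[Si](Cl)(C(C)C)C(C)C
Why: Silyl ether formation takes the para hydroxyl and one of the two equivalent ortho hydroxyls, while the last hydroxyl stays free because it is hydrogen-bonded to the acetyl group; the bulky silyl group is chosen so that it will not migrate to an enolate oxygen later.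

Step 8
Reactants: 12 1-[2-hydroxy-4,6-bis(TIPSO)phenyl]ethan-1-one
Product: 13 1-[2-hydroxy-3-iodo-4,6-bis(TIPSO)phenyl]ethan-1-one
Conditions: N-iodosuccinimide (1.05 equiv), CH2Cl2, 0 °C, dark
Reagents that add atoms: N-iodosuccinimide, O=C1CCC(=O)N1I
Why: Electrophilic aromatic iodination of the phenol should go ortho to the free hydroxyl, since the only other open ring position is buried between two triisopropylsilyloxy groups.

Step 9
Reactants: 13 1-[2-hydroxy-3-iodo-4,6-bis(TIPSO)phenyl]ethan-1-one; 10 [2,4-bis(TBSO)phenyl]methanol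
Product: 14 1-[2-{[2,4-bis(TBSO)phenyl]methoxy}-3-iodo-4,6-bis(TIPSO)phenyl]ethan-1-one
Conditions: PPh3, DIAD, THF, 0 °C to rt
Reagents that add atoms: none
Why: The Mitsunobu reaction joins the acidic chelated phenol to the electron-rich benzylic alcohol under neutral conditions that leave the aryl silyl ethers and the iodide untouched, and it places the future C2 methylene on the oxygen that becomes O1.

Step 10
Reactants: 7 (S)-lavandulyl iodide; 14 1-[2-{[2,4-bis(TBSO)phenyl]methoxy}-3-iodo-4,6-bis(TIPSO)phenyl]ethan-1-one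
Product: 16 1-[2-{[2,4-bis(TBSO)phenyl]methoxy}-3-[(2R)-lavandulyl]-4,6-bis(TIPSO)phenyl]ethan-1-one, via (S)-lavandulylzinc iodide 15 (not isolated)
Conditions: 7, Zn dust (activated with BrCH2CH2Br and Me3SiCl), LiCl, THF, 40 °C; then 14, Pd(OAc)2 (3 mol %), SPhos (6 mol %), THF, 50 °C
Reagents that add atoms: zinc, [Zn] (found in 15 only, not in 16)
Why: In this Negishi coupling zinc inserts into the primary C–I bond without touching the β-stereocentre, and the alkylzinc iodide couples with the aryl iodide under a palladium/biarylphosphine catalyst that tolerates the ketone, the silyl ethers and the two ortho substituents.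

Step 11
Reactants: 16 1-[2-{[2,4-bis(TBSO)phenyl]methoxy}-3-[(2R)-lavandulyl]-4,6-bis(TIPSO)phenyl]ethan-1-one
Product: 18 2-diazo-1-[2-{[2,4-bis(TBSO)phenyl]methoxy}-3-[(2R)-lavandulyl]-4,6-bis(TIPSO)phenyl]ethan-1-one, via trifluoroacetyl ketone 17 (not isolated)
Conditions: LiN(SiMe3)2, THF, −78 °C; CF3CO2CH2CF3; then MsN3, Et3N, H2O (1 equiv), MeCN, rt
Reagents that add atoms: methanesulfonyl azide, CS(=O)(=O)N=[N+]=[N-]; 2,2,2-trifluoroethyl trifluoroacetate, O=C(OCC(F)(F)F)C(F)(F)F (its trifluoroacetyl group is found in 17 only)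
Why: In this Regitz-type deacylative diazo transfer the kinetic enolate is trifluoroacetylated and the activated 1,3-diketone takes the diazo group from the sulfonyl azide with loss of the trifluoroacetyl group, which gives the diazomethyl ketone from a methyl ketone that cannot be diazotised directly.

Step 12
Reactants: 18 2-diazo-1-[2-{[2,4-bis(TBSO)phenyl]methoxy}-3-[(2R)-lavandulyl]-4,6-bis(TIPSO)phenyl]ethan-1-one
Product: 19 (2S)-2-[2,4-bis(TBSO)phenyl]-8-[(2R)-lavandulyl]-5,7-bis(TIPSO)-2,3-dihydro-4H-chromen-4-one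
Conditions: Rh2(PTTL)4 (1 mol %; enantiomer chosen for the 2S product), CH2Cl2, 0 °C, slow addition of 18
Reagents that add atoms: none
Why: Rh2(PTTL)4 expels N2 from 18 to give an electrophilic dirhodium carbene at C3, which inserts into one C2–H bond of the O1–CH2–aryl group through a three-centre, hydride-transfer-like transition state in which the positive charge building up at C2 is carried by O1 and by the 2,4-bis(silyloxy)phenyl ring, so that the C2–C3 bond forms and the catalyst is released. The closest known reaction type is the intramolecular C–H insertion of 2-alkoxyaryl diazomethyl ketones to chroman-4-ones under chiral dirhodium tetracarboxylates. Ring C closes as a six-membered ring (C3, C4, C4a, C8a, O1, C2) by 1,6-insertion, the usual five-membered mode being unavailable because the atom in the 1,5-position is O1. The new stereocentre C2 is set by the catalyst, whose chiral carboxylate wall decides which of the two diastereotopic C2–H bonds is presented to the carbene, and not by the remote lavandulyl centre. The step needs insertion at C2 to win over oxonium-ylide formation at O1 with 1,2-benzyl shift, over insertion into the group on O5 and over cyclopropanation of the two side-chain alkenes; the weakly basic, doubly flanked aryl ether oxygen, the silyl group on O5 (no C–H within six atoms) and the meta placement of the lavandulyl chain, whose alkenes could only be reached through eight-membered or larger rings, should secure this.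

Step 13
Reactants: 19 (2S)-2-[2,4-bis(TBSO)phenyl]-8-[(2R)-lavandulyl]-5,7-bis(TIPSO)-2,3-dihydro-4H-chromen-4-one
Product: 20 (2R,3R)-2-[2,4-bis(TBSO)phenyl]-3-hydroxy-8-[(2R)-lavandulyl]-5,7-bis(TIPSO)-2,3-dihydro-4H-chromen-4-one
Conditions: NaN(SiMe3)2, THF, −78 °C; 2-(phenylsulfonyl)-3-phenyloxaziridine, −78 °C; AcOH quench at −78 °C
Reagents that add atoms: 2-(phenylsulfonyl)-3-phenyloxaziridine, O=S(=O)(c1ccccc1)N1OC1c1ccccc1
Why: In this enolate hydroxylation with an N-sulfonyloxaziridine (Davis oxidation) the sodium enolate of 19 should be oxidised at C3 on the face opposite to the C2 aryl group, which gives the 2,3-trans (2R,3R) ketol without affecting the alkenes.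

Step 14
Reactants: 20 (2R,3R)-2-[2,4-bis(TBSO)phenyl]-3-hydroxy-8-[(2R)-lavandulyl]-5,7-bis(TIPSO)-2,3-dihydro-4H-chromen-4-one
Product: 21 kushenol X
Conditions: Bu4NF (4.5 equiv), AcOH (4.5 equiv), THF, 0 °C
Reagents that add atoms: none
Why: Fluoride-induced cleavage of the four aryl silyl ethers, buffered with acetic acid so that the free phenols are not held as phenoxides, should leave the alkenes and both ring C stereocentres untouched.

**Compound list**

1 | (S)-4-benzyl-1,3-oxazolidin-2-one | O=C1OC[C@H](Cc2ccccc2)N1 | starting material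
2 | 3-methylbut-2-enoyl chloride | CC(C)=CC(=O)Cl | starting material
3 | (S)-4-benzyl-3-(3-methylbut-2-enoyl)-1,3-oxazolidin-2-one | CC(C)=CC(=O)N1[C@@H](Cc2ccccc2)COC1=O | intermediate
4 | prenyl bromide (1-bromo-3-methylbut-2-ene) | CC(C)=CCBr | starting material
5 | (S)-4-benzyl-3-[(2S)-5-methyl-2-(prop-1-en-2-yl)hex-4-enoyl]-1,3-oxazolidin-2-one | C=C(C)[C@H](CC=C(C)C)C(=O)N1[C@@H](Cc2ccccc2)COC1=O | intermediate
6 | (S)-lavandulol, (2S)-5-methyl-2-(prop-1-en-2-yl)hex-4-en-1-ol | C=C(C)[C@H](CC=C(C)C)CO | intermediate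
7 | (S)-lavandulyl iodide, (3S)-3-(iodomethyl)-2,6-dimethylhepta-1,5-diene | C=C(C)[C@H](CC=C(C)C)CI | intermediate
8 | 2,4-dihydroxybenzaldehyde | O=Cc1ccc(O)cc1O | starting material
9 | 2,4-bis(TBSO)benzaldehyde | O=Cc1ccc(O[Si](C)(C)C(C)(C)C)cc1O[Si](C)(C)C(C)(C)C | intermediate
10 | [2,4-bis(TBSO)phenyl]methanol | OCc1ccc(O[Si](C)(C)C(C)(C)C)cc1O[Si](C)(C)C(C)(C)C | intermediate
11 | 1-(2,4,6-trihydroxyphenyl)ethan-1-one | CC(=O)c1c(O)cc(O)cc1O | starting material
12 | 1-[2-hydroxy-4,6-bis(TIPSO)phenyl]ethan-1-one | CC(=O)c1c(O)cc(O[Si](C(C)C)(C(C)C)C(C)C)cc1O[Si](C(C)C)(C(C)C)C(C)C | intermediate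
13 | 1-[2-hydroxy-3-iodo-4,6-bis(TIPSO)phenyl]ethan-1-one | CC(=O)c1c(O)c(I)c(O[Si](C(C)C)(C(C)C)C(C)C)cc1O[Si](C(C)C)(C(C)C)C(C)C | intermediate
14 | 1-[2-{[2,4-bis(TBSO)phenyl]methoxy}-3-iodo-4,6-bis(TIPSO)phenyl]ethan-1-one | CC(=O)c1c(OCc2ccc(O[Si](C)(C)C(C)(C)C)cc2O[Si](C)(C)C(C)(C)C)c(I)c(O[Si](C(C)C)(C(C)C)C(C)C)cc1O[Si](C(C)C)(C(C)C)C(C)C | intermediate
15 | (S)-lavandulylzinc iodide, iodo[(2S)-5-methyl-2-(prop-1-en-2-yl)hex-4-en-1-yl]zinc | C=C(C)[C@H](CC=C(C)C)C[Zn]I | intermediate
16 | 1-[2-{[2,4-bis(TBSO)phenyl]methoxy}-3-[(2R)-lavandulyl]-4,6-bis(TIPSO)phenyl]ethan-1-one | C=C(C)[C@H](CC=C(C)C)Cc1c(O[Si](C(C)C)(C(C)C)C(C)C)cc(O[Si](C(C)C)(C(C)C)C(C)C)c(C(C)=O)c1OCc1ccc(O[Si](C)(C)C(C)(C)C)cc1O[Si](C)(C)C(C)(C)C | intermediate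
17 | 1-[2-{[2,4-bis(TBSO)phenyl]methoxy}-3-[(2R)-lavandulyl]-4,6-bis(TIPSO)phenyl]-4,4,4-trifluorobutane-1,3-dione (trifluoroacetyl ketone) | C=C(C)[C@H](CC=C(C)C)Cc1c(O[Si](C(C)C)(C(C)C)C(C)C)cc(O[Si](C(C)C)(C(C)C)C(C)C)c(C(=O)CC(=O)C(F)(F)F)c1OCc1ccc(O[Si](C)(C)C(C)(C)C)cc1O[Si](C)(C)C(C)(C)C | intermediate
18 | 2-diazo-1-[2-{[2,4-bis(TBSO)phenyl]methoxy}-3-[(2R)-lavandulyl]-4,6-bis(TIPSO)phenyl]ethan-1-one | C=C(C)[C@H](CC=C(C)C)Cc1c(O[Si](C(C)C)(C(C)C)C(C)C)cc(O[Si](C(C)C)(C(C)C)C(C)C)c(C(=O)C=[N+]=[N-])c1OCc1ccc(O[Si](C)(C)C(C)(C)C)cc1O[Si](C)(C)C(C)(C)C | intermediate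
19 | (2S)-2-[2,4-bis(TBSO)phenyl]-8-[(2R)-lavandulyl]-5,7-bis(TIPSO)-2,3-dihydro-4H-chromen-4-one | C=C(C)[C@H](CC=C(C)C)Cc1c(O[Si](C(C)C)(C(C)C)C(C)C)cc(O[Si](C(C)C)(C(C)C)C(C)C)c2c1O[C@H](c1ccc(O[Si](C)(C)C(C)(C)C)cc1O[Si](C)(C)C(C)(C)C)CC2=O | intermediate
20 | (2R,3R)-2-[2,4-bis(TBSO)phenyl]-3-hydroxy-8-[(2R)-lavandulyl]-5,7-bis(TIPSO)-2,3-dihydro-4H-chromen-4-one | C=C(C)[C@H](CC=C(C)C)Cc1c(O[Si](C(C)C)(C(C)C)C(C)C)cc(O[Si](C(C)C)(C(C)C)C(C)C)c2c1O[C@H](c1ccc(O[Si](C)(C)C(C)(C)C)cc1O[Si](C)(C)C(C)(C)C)[C@@H](O)C2=O | intermediate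
21 | kushenol X, (2R,3R)-2-(2,4-dihydroxyphenyl)-3,5,7-trihydroxy-8-[(2R)-lavandulyl]-2,3-dihydro-4H-chromen-4-one | C=C(C)[C@H](CC=C(C)C)Cc1c(O)cc(O)c2c1O[C@H](c1ccc(O)cc1O)[C@@H](O)C2=O | target

**Count**

Total step count: 14. Longest linear sequence: 9 steps (steps 1, 2, 3, 4, 10, 11, 12, 13, 14).

**Steps most likely to fail, with fallbacks**

Step 12 (key step). What may go wrong: the carbene is intercepted by the lone pair of O1 to give a five-membered oxonium ylide that undergoes a 1,2-shift of the electron-rich benzyl group (Stevens shift), or the catalyst discriminates poorly between the two diastereotopic C2–H bonds. Fallback: ring C is closed through O1–C2 instead of C2–C3, by the chalcone epoxide route. Setting out from 13, MOMCl/iPr2NEt gives 1-[3-iodo-2-(methoxymethoxy)-4,6-bis(TIPSO)phenyl]ethan-1-one F1. Negishi coupling with 15 as in step 10 gives 1-[3-[(2R)-lavandulyl]-2-(methoxymethoxy)-4,6-bis(TIPSO)phenyl]ethan-1-one F2. Its lithium enolate (LiN(SiMe3)2, THF, −78 °C) adds to aldehyde 9 to give 3-[2,4-bis(TBSO)phenyl]-3-hydroxy-1-[3-[(2R)-lavandulyl]-2-(methoxymethoxy)-4,6-bis(TIPSO)phenyl]propan-1-one F3 (not isolated), which MsCl/Et3N dehydrates in the same flask to (E)-3-[2,4-bis(TBSO)phenyl]-1-[3-[(2R)-lavandulyl]-2-(methoxymethoxy)-4,6-bis(TIPSO)phenyl]prop-2-en-1-one F4. Juliá–Colonna epoxidation (poly-L-leucine, urea–H2O2, DBU, THF), which is selective for the enone over the isolated alkenes, should give {(2R,3S)-3-[2,4-bis(TBSO)phenyl]oxiran-2-yl}[3-[(2R)-lavandulyl]-2-(methoxymethoxy)-4,6-bis(TIPSO)phenyl]methanone F5. MgBr2·OEt2 in CH2Cl2 then removes the chelated methoxymethyl group to give {(2R,3S)-3-[2,4-bis(TBSO)phenyl]oxiran-2-yl}[2-hydroxy-3-[(2R)-lavandulyl]-4,6-bis(TIPSO)phenyl]methanone F6 (not isolated), whose phenol opens the epoxide at the benzylic carbon with inversion (6-endo). This gives 20 with the C3 hydroxyl already in place; the route is rejoined at 20, before step 14, and steps 9 to 13 are bypassed.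

Step 13. What may go wrong: β-elimination of the ring oxygen from the sodium enolate (ring opening to the chalcone phenoxide and reclosure, which would scramble C2), or migration of the silyl group from O5 to the enolate oxygen. Fallback: the metal enolate is avoided. Setting out from 19, soft enolisation with Me3SiOTf/Et3N (CH2Cl2, 0 °C) gives (2S)-2-[2,4-bis(TBSO)phenyl]-8-[(2R)-lavandulyl]-5,7-bis(TIPSO)-4-(trimethylsilyloxy)-2H-chromene F7. Rubottom oxidation with one equivalent of dimethyldioxirane (acetone/CH2Cl2, −78 °C), to which the electron-rich enol ether should respond much faster than the side-chain alkenes, should take place anti to the C2 aryl group and, after silyl shift, give (2R,3R)-2-[2,4-bis(TBSO)phenyl]-8-[(2R)-lavandulyl]-5,7-bis(TIPSO)-3-(trimethylsilyloxy)-2,3-dihydro-4H-chromen-4-one F8. F8 is taken into the conditions of step 14 as such, where the fifth silyl group is removed with the others, and the route is rejoined at 21.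

Step 10. What may go wrong: slow oxidative addition and transmetalation at an iodide flanked by two ortho oxygen substituents, and cleavage of the acid-labile, electron-rich benzyl ether by zinc salts at 50 °C. Fallback: the order of coupling and etherification is inverted, so that the coupling runs next to a small anionic oxygen and in the absence of the benzyl ether. Setting out from 13, deprotonation with NaH and coupling of the sodium phenoxide with 15 under the same palladium catalyst gives 1-[2-hydroxy-3-[(2R)-lavandulyl]-4,6-bis(TIPSO)phenyl]ethan-1-one F9. Mitsunobu etherification of F9 with 10 (PPh3, DIAD, THF) then gives 16, where the route is rejoined.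

**Further compounds**

F1 | step 12 | 1-[3-iodo-2-(methoxymethoxy)-4,6-bis(TIPSO)phenyl]ethan-1-one | COCOc1c(I)c(O[Si](C(C)C)(C(C)C)C(C)C)cc(O[Si](C(C)C)(C(C)C)C(C)C)c1C(C)=O
F2 | step 12 | 1-[3-[(2R)-lavandulyl]-2-(methoxymethoxy)-4,6-bis(TIPSO)phenyl]ethan-1-one | C=C(C)[C@H](CC=C(C)C)Cc1c(O[Si](C(C)C)(C(C)C)C(C)C)cc(O[Si](C(C)C)(C(C)C)C(C)C)c(C(C)=O)c1OCOC
F3 | step 12 | 3-[2,4-bis(TBSO)phenyl]-3-hydroxy-1-[3-[(2R)-lavandulyl]-2-(methoxymethoxy)-4,6-bis(TIPSO)phenyl]propan-1-one | C=C(C)[C@H](CC=C(C)C)Cc1c(O[Si](C(C)C)(C(C)C)C(C)C)cc(O[Si](C(C)C)(C(C)C)C(C)C)c(C(=O)CC(O)c2ccc(O[Si](C)(C)C(C)(C)C)cc2O[Si](C)(C)C(C)(C)C)c1OCOC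
F4 | step 12 | (E)-3-[2,4-bis(TBSO)phenyl]-1-[3-[(2R)-lavandulyl]-2-(methoxymethoxy)-4,6-bis(TIPSO)phenyl]prop-2-en-1-one | C=C(C)[C@H](CC=C(C)C)Cc1c(O[Si](C(C)C)(C(C)C)C(C)C)cc(O[Si](C(C)C)(C(C)C)C(C)C)c(C(=O)/C=C/c2ccc(O[Si](C)(C)C(C)(C)C)cc2O[Si](C)(C)C(C)(C)C)c1OCOC
F5 | step 12 | {(2R,3S)-3-[2,4-bis(TBSO)phenyl]oxiran-2-yl}[3-[(2R)-lavandulyl]-2-(methoxymethoxy)-4,6-bis(TIPSO)phenyl]methanone | C=C(C)[C@H](CC=C(C)C)Cc1c(O[Si](C(C)C)(C(C)C)C(C)C)cc(O[Si](C(C)C)(C(C)C)C(C)C)c(C(=O)[C@@H]2O[C@H]2c3ccc(O[Si](C)(C)C(C)(C)C)cc3O[Si](C)(C)C(C)(C)C)c1OCOC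
F6 | step 12 | {(2R,3S)-3-[2,4-bis(TBSO)phenyl]oxiran-2-yl}[2-hydroxy-3-[(2R)-lavandulyl]-4,6-bis(TIPSO)phenyl]methanone | C=C(C)[C@H](CC=C(C)C)Cc1c(O[Si](C(C)C)(C(C)C)C(C)C)cc(O[Si](C(C)C)(C(C)C)C(C)C)c(C(=O)[C@@H]2O[C@H]2c3ccc(O[Si](C)(C)C(C)(C)C)cc3O[Si](C)(C)C(C)(C)C)c1O
F7 | step 13 | (2S)-2-[2,4-bis(TBSO)phenyl]-8-[(2R)-lavandulyl]-5,7-bis(TIPSO)-4-(trimethylsilyloxy)-2H-chromene | C=C(C)[C@H](CC=C(C)C)Cc1c(O[Si](C(C)C)(C(C)C)C(C)C)cc(O[Si](C(C)C)(C(C)C)C(C)C)c2c1O[C@H](c1ccc(O[Si](C)(C)C(C)(C)C)cc1O[Si](C)(C)C(C)(C)C)C=C2O[Si](C)(C)C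
F8 | step 13 | (2R,3R)-2-[2,4-bis(TBSO)phenyl]-8-[(2R)-lavandulyl]-5,7-bis(TIPSO)-3-(trimethylsilyloxy)-2,3-dihydro-4H-chromen-4-one | C=C(C)[C@H](CC=C(C)C)Cc1c(O[Si](C(C)C)(C(C)C)C(C)C)cc(O[Si](C(C)C)(C(C)C)C(C)C)c2c1O[C@H](c1ccc(O[Si](C)(C)C(C)(C)C)cc1O[Si](C)(C)C(C)(C)C)[C@@H](O[Si](C)(C)C)C2=O
F9 | step 10 | 1-[2-hydroxy-3-[(2R)-lavandulyl]-4,6-bis(TIPSO)phenyl]ethan-1-one | C=C(C)[C@H](CC=C(C)C)Cc1c(O[Si](C(C)C)(C(C)C)C(C)C)cc(O[Si](C(C)C)(C(C)C)C(C)C)c(C(C)=O)c1O
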